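**Plan**

- Retrosynthesis: the two pyrrole amide C–N bonds are cut first, then the two benzylic C–N bonds of a temporary threo-1,2-diphenylethane-1,2-diyl bridge between the two nitrogen atoms, then both cyclobutane bonds, CH(CH2N)–CH(CH2N) and CH(imidazolyl)–CH(imidazolyl), in one [2+2] event. The 2-aminoimidazoles are carried as imidazo[1,2-a]pyrimidines.
- Enabling feature: the cyclobutane is the C2-symmetric head-to-head dimer of one 3-(azolyl)allylamine unit. Its two adjacent ring carbons that bear the imidazole rings can each hold a heteroaryl-stabilised radical, and its two trans CH2–N arms end in nitrogen atoms that a two-carbon chiral bridge can span as an eight-membered 1,4-diazocane ring.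
- Forward: Wittig homologation to the enal, double reductive amination onto threo-1,2-diphenylethane-1,2-diamine, sensitised intramolecular [2+2] (diazocane ring first, cyclobutane second), hydrazine unmasking of both aminoimidazoles, hydrogenolytic removal of the bridge, double acylation.
- Stereochemistry: all four stereocentres arise in the [2+2]. The all-trans relative configuration comes from stepwise diradical closure, the absolute configuration from the diamine bridge.

Key step: step 3

Assumption: induction by the diamine bridge is expected from the conformational model given under step 3 and is not backed by a direct precedent; the diamine is defined as the enantiomer that gives (1R,8R)-8.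

**Route**

Step 1
Reactants: 1 imidazo[1,2-a]pyrimidine-2-carbaldehyde; 2 (triphenylphosphoranylidene)acetaldehyde
Product: 3 (E)-3-(imidazo[1,2-a]pyrimidin-2-yl)prop-2-enal
Conditions: 2 (1.05 equiv), toluene, 80 °C
Reagents that add atoms: none
Why: Wittig olefination with the stabilised formyl ylide should give the (E)-enal, and the conjugated product is a poorer electrophile than 1, which limits a second homologation.

Step 2
Reactants: 3 (E)-3-(imidazo[1,2-a]pyrimidin-2-yl)prop-2-enal (2.05 equiv); 4 threo-1,2-diphenylethane-1,2-diamine (enantiomer as required for 8)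
Product: 6 threo-N,N'-bis[(E)-3-(imidazo[1,2-a]pyrimidin-2-yl)prop-2-en-1-yl]-1,2-diphenylethane-1,2-diamine, via bis-imine 5 (not isolated)
Conditions: MgSO4, CH2Cl2, rt; then NaBH(OAc)3, AcOH, 0 °C to rt
Reagents that add atoms: none
Why: Stepwise reductive amination: both primary amino groups condense with the enal to the bis(1-azadiene) 5, whose protonated C=N bonds should take hydride in 1,2 fashion, so that each nitrogen is alkylated once and the alkene geometry and the two benzylic stereocentres stay untouched.

Step 3
Reactants: 6 threo-N,N'-bis[(E)-3-(imidazo[1,2-a]pyrimidin-2-yl)prop-2-en-1-yl]-1,2-diphenylethane-1,2-diamine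
Product: 8 (1R,8R,9S,10S)-9,10-bis(imidazo[1,2-a]pyrimidin-2-yl)-trans-4,5-diphenyl-3,6-diazabicyclo[6.2.0]decane, via triplet 1,4-diradical 7 (not isolated)
Conditions: fac-Ir(ppy)3 (2 mol%), degassed MeCN (5 mM), 450 nm LEDs, rt
Reagents that add atoms: none
Why: Proposed new method: triplet energy transfer from excited fac-Ir(ppy)3 to one 2-vinylimidazo[1,2-a]pyrimidine chromophore of 6 should give a twisted alkene triplet whose CH2-bearing carbon adds to the CH2-bearing carbon of the second alkene (8-exo-trig, closing the 1,4-diazocane ring) to give the doubly heteroaryl-stabilised triplet 1,4-diradical 7, which after intersystem crossing closes the cyclobutane by radical recombination. The closest known reaction types are the visible-light-sensitised [2+2] cycloaddition of styrenes, the head-to-head photodimerisation of heteroaryl alkenes and the photodimerisation of cinnamates held on chiral diol tethers; the new element is the eight-membered bridge through the two nitrogen atoms of a chiral vicinal diamine. Head-to-head regiochemistry is secured because only bond formation between the two inner alkene carbons leaves both radicals on carbons that bear the bicyclic azole, and the intramolecular course is secured by high dilution. The trans relation at the two CH2-bearing carbons should follow from both radical-bearing arms taking pseudo-equatorial positions on the forming ring, and the two heteroaryl-bearing carbons are set in the freely rotating diradical, which should close with each heteroaryl group trans to its neighbouring ring CH2 and to the other heteroaryl group (all-trans, the least hindered cyclobutane). The absolute configuration is controlled by the diamine: its N–C–C–N unit keeps the gauche arrangement with both phenyl groups pseudo-equatorial, and on a boat-chair eight-membered ring this should impose a torsion of one sign on the C–C bond formed across the ring, which with the required enantiomer corresponds to the (1R,8R) configuration of 8 and to the target. The step needs facial selectivity between the two trans-fused diastereomers, which rests on this conformational preference, and the product holds no conjugated alkene, so it should not be sensitised further.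

Step 4
Reactants: 8 (1R,8R,9S,10S)-9,10-bis(imidazo[1,2-a]pyrimidin-2-yl)-trans-4,5-diphenyl-3,6-diazabicyclo[6.2.0]decane
Product: 9 5,5'-[(1R,8R,9S,10S)-trans-4,5-diphenyl-3,6-diazabicyclo[6.2.0]decane-9,10-diyl]bis(1H-imidazol-2-amine)
Conditions: N2H4·H2O (excess), EtOH, 90 °C, sealed tube
Reagents that add atoms: none
Why: Hydrazinolysis of the imidazo[1,2-a]pyrimidine ring: hydrazine should add to C5 and C7 of each pyrimidine ring and carry off the three-carbon unit as pyrazole, leaving the bridgehead nitrogen as imidazole N–H and the other ring nitrogen as the 2-amino group, without touching the amines or the stereocentres.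

Step 5
Reactants: 9 5,5'-[(1R,8R,9S,10S)-trans-4,5-diphenyl-3,6-diazabicyclo[6.2.0]decane-9,10-diyl]bis(1H-imidazol-2-amine)
Product: 10 5,5'-[(1S,2S,3R,4R)-3,4-bis(aminomethyl)cyclobutane-1,2-diyl]bis(1H-imidazol-2-amine)
Conditions: H2 (4 bar), Pd(OH)2/C, MeOH–AcOH, 45 °C; free base by ion exchange
Reagents that add atoms: none
Why: Hydrogenolysis of benzylic C–N bonds (N-debenzylation type): both nitrogen atoms sit on CHPh carbons, so the two C–N bonds should be cleaved in turn and the bridge released as 1,2-diphenylethane, while the protonated 2-aminoimidazoles and the cyclobutane are inert.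

Step 6
Reactants: 10 5,5'-[(1S,2S,3R,4R)-3,4-bis(aminomethyl)cyclobutane-1,2-diyl]bis(1H-imidazol-2-amine); 11 2,2,2-trichloro-1-(1H-pyrrol-2-yl)ethan-1-one (2.1 equiv)
Product: 12 N,N'-{[(1R,2R,3S,4S)-3,4-bis(2-amino-1H-imidazol-5-yl)cyclobutane-1,2-diyl]bis(methylene)}bis(1H-pyrrole-2-carboxamide)
Conditions: DMF, rt
Reagents that add atoms: none
Why: Haloform-type acylation of amines by a trichloromethyl ketone: the two primary alkylamines are far more nucleophilic than the guanidine-like 2-aminoimidazoles and should displace CCl3 as chloroform, the standard way to attach pyrrole-2-carbonyl groups to aminoimidazole-containing amines of this alkaloid family.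

**Compound list**

1 | imidazo[1,2-a]pyrimidine-2-carbaldehyde | O=Cc1cn2cccnc2n1 | starting material
2 | (triphenylphosphoranylidene)acetaldehyde | O=CC=P(c1ccccc1)(c1ccccc1)c1ccccc1 | starting material
3 | (E)-3-(imidazo[1,2-a]pyrimidin-2-yl)prop-2-enal | O=C/C=C/c1cn2cccnc2n1 | intermediate
4 | threo-1,2-diphenylethane-1,2-diamine (one enantiomer; its stereochemistry not shown in 4–9) | NC(c1ccccc1)C(N)c1ccccc1 | starting material
5 | threo-N,N'-bis[(E)-3-(imidazo[1,2-a]pyrimidin-2-yl)prop-2-en-1-ylidene]-1,2-diphenylethane-1,2-diamine (bis-imine, not isolated) | n1c2ncccn2cc1/C=C/C=N/C(c1ccccc1)C(/N=C/C=C/c1cn2cccnc2n1)c1ccccc1 | intermediate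
6 | threo-N,N'-bis[(E)-3-(imidazo[1,2-a]pyrimidin-2-yl)prop-2-en-1-yl]-1,2-diphenylethane-1,2-diamine | n1c2ncccn2cc1/C=C/CNC(c1ccccc1)C(NC/C=C/c1cn2cccnc2n1)c1ccccc1 | intermediate
7 | triplet 1,4-diradical: trans-2,3-diphenyl-1,4-diazocane with trans (imidazo[1,2-a]pyrimidin-2-yl)methyl radical arms on C6 and C7, ring configuration as in 8 (not isolated) | n1c2ncccn2cc1[CH][C@@H]3CNC(c4ccccc4)C(c4ccccc4)NC[C@H]3[CH]c1cn2cccnc2n1 | intermediate
8 | (1R,8R,9S,10S)-9,10-bis(imidazo[1,2-a]pyrimidin-2-yl)-trans-4,5-diphenyl-3,6-diazabicyclo[6.2.0]decane | n1c2ncccn2cc1[C@H]3[C@@H]4CNC(c5ccccc5)C(c5ccccc5)NC[C@H]4[C@@H]3c1cn2cccnc2n1 | intermediate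
9 | 5,5'-[(1R,8R,9S,10S)-trans-4,5-diphenyl-3,6-diazabicyclo[6.2.0]decane-9,10-diyl]bis(1H-imidazol-2-amine) | Nc1ncc([C@H]3[C@@H]4CNC(c5ccccc5)C(c5ccccc5)NC[C@H]4[C@@H]3c6cnc(N)[nH]6)[nH]1 | intermediate
10 | 5,5'-[(1S,2S,3R,4R)-3,4-bis(aminomethyl)cyclobutane-1,2-diyl]bis(1H-imidazol-2-amine) | Nc1ncc([C@H]2[C@H](CN)[C@@H](CN)[C@@H]2c2cnc(N)[nH]2)[nH]1 | intermediate
11 | 2,2,2-trichloro-1-(1H-pyrrol-2-yl)ethan-1-one | O=C(c1ccc[nH]1)C(Cl)(Cl)Cl | starting material
12 | N,N'-{[(1R,2R,3S,4S)-3,4-bis(2-amino-1H-imidazol-5-yl)cyclobutane-1,2-diyl]bis(methylene)}bis(1H-pyrrole-2-carboxamide) | Nc1ncc([C@H]2[C@H](CNC(=O)c3ccc[nH]3)[C@@H](CNC(=O)c3ccc[nH]3)[C@@H]2c2cnc(N)[nH]2)[nH]1 | target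

Total step count: 6. Longest linear sequence: 6 steps (1 → 3 → 6 → 8 → 9 → 10 → 12).

**Steps most likely to fail**

1. Step 3 (Proposed new method). The eight-membered ring closure may be slow against triplet decay, intermolecular dimerisation or oligomerisation may compete, or the two trans-fused modes may be poorly discriminated. The fallback sets out from 3 and comes back at 10, using the known intermolecular variant and a separable chiral N-substituent. Enal 3 is condensed with (S)-1-phenylethylamine to (1E,2E)-3-(imidazo[1,2-a]pyrimidin-2-yl)-N-[(1S)-1-phenylethyl]prop-2-en-1-imine F1 and reduced with NaBH(OAc)3 to (E)-3-(imidazo[1,2-a]pyrimidin-2-yl)-N-[(1S)-1-phenylethyl]prop-2-en-1-amine F2. Ir-sensitised head-to-head dimerisation of F2 at high concentration should give the all-trans dimer as two diastereomers that differ in the sense of the cyclobutane relative to the two (S)-phenylethyl groups. The isomer with the ring configuration of the target, 1,1'-[(1R,2R,3S,4S)-3,4-bis(imidazo[1,2-a]pyrimidin-2-yl)cyclobutane-1,2-diyl]bis{N-[(1S)-1-phenylethyl]methanamine} F3, is separated by chromatography or salt crystallisation. Hydrazine converts it into 5,5'-[(1S,2S,3R,4R)-3,4-bis({[(1S)-1-phenylethyl]amino}methyl)cyclobutane-1,2-diyl]bis(1H-imidazol-2-amine) F4, and hydrogenolysis of the two N-(1-phenylethyl) groups gives 10.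

2. Step 5. Cleavage of the second benzylic C–N bond may stall through catalyst poisoning by the basic polyamine or steric shielding of the diphenylethane unit. The fallback sets out from 8 and comes back at 10, removing the bridge oxidatively before the aminoimidazoles are unmasked. Pb(OAc)4 cleaves the C–C bond of the vicinal diamine in 8 to 1,1'-[(1R,2R,3S,4S)-3,4-bis(imidazo[1,2-a]pyrimidin-2-yl)cyclobutane-1,2-diyl]bis[N-(E)-benzylidenemethanamine] F5. Heating F5 with hydrazine hydrate should both exchange the two benzylidene groups and open the two pyrimidine rings, giving 10.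

3. Step 2. Conjugate reduction, double alkylation at one nitrogen or aminal (imidazolidine) formation may compete with clean 1,2-reduction of the bis-imine. The fallback sets out from 3 (with 4) and comes back at 6, forming the C–N bonds by allylic substitution. Luche reduction of 3 gives (E)-3-(imidazo[1,2-a]pyrimidin-2-yl)prop-2-en-1-ol F6, methyl chloroformate gives (E)-3-(imidazo[1,2-a]pyrimidin-2-yl)prop-2-en-1-yl methyl carbonate F7, and Pd(PPh3)4-catalysed Tsuji–Trost amination of F7 (2 equiv) with diamine 4 should give the linear (E)-bis-allylamine 6.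

**Further compounds**

F1 | step 3 | (1E,2E)-3-(imidazo[1,2-a]pyrimidin-2-yl)-N-[(1S)-1-phenylethyl]prop-2-en-1-imine | C[C@H](/N=C/C=C/c1cn2cccnc2n1)c1ccccc1
F2 | step 3 | (E)-3-(imidazo[1,2-a]pyrimidin-2-yl)-N-[(1S)-1-phenylethyl]prop-2-en-1-amine | C[C@H](NC/C=C/c1cn2cccnc2n1)c1ccccc1
F3 | step 3 | 1,1'-[(1R,2R,3S,4S)-3,4-bis(imidazo[1,2-a]pyrimidin-2-yl)cyclobutane-1,2-diyl]bis{N-[(1S)-1-phenylethyl]methanamine} | n1c2ncccn2cc1[C@H]3[C@H](CN[C@@H](C)c4ccccc4)[C@@H](CN[C@@H](C)c4ccccc4)[C@@H]3c1cn2cccnc2n1
F4 | step 3 | 5,5'-[(1S,2S,3R,4R)-3,4-bis({[(1S)-1-phenylethyl]amino}methyl)cyclobutane-1,2-diyl]bis(1H-imidazol-2-amine) | Nc1ncc([C@H]3[C@H](CN[C@@H](C)c4ccccc4)[C@@H](CN[C@@H](C)c4ccccc4)[C@@H]3c5cnc(N)[nH]5)[nH]1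
F5 | step 5 | 1,1'-[(1R,2R,3S,4S)-3,4-bis(imidazo[1,2-a]pyrimidin-2-yl)cyclobutane-1,2-diyl]bis[N-(E)-benzylidenemethanamine] | n1c2ncccn2cc1[C@H]3[C@H](C/N=C/c4ccccc4)[C@@H](C/N=C/c4ccccc4)[C@@H]3c1cn2cccnc2n1
F6 | step 2 | (E)-3-(imidazo[1,2-a]pyrimidin-2-yl)prop-2-en-1-ol | OC/C=C/c1cn2cccnc2n1
F7 | step 2 | (E)-3-(imidazo[1,2-a]pyrimidin-2-yl)prop-2-en-1-yl methyl carbonate | COC(=O)OC/C=C/c1cn2cccnc2n1
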